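How much of Z has reacted after 5.0 min in alder and in ash, and does more L raise it?

all flasks: Z 20 mM
- theta: L 17 mM; run made earlier
- zeta: L 31 mM; run made earlier
- alder: L 30.0 mM; time 5.0 min
- ash: L 39.0 mM; time 5.0 min

| run | time / min | Z / % | Q / % |
|---|---|---|---|
| theta | 0.200 | 81.8 | 9.8 |
| theta | 0.333 | 73.6 | 18.1 |
| theta | 0.500 | 64.8 | 20.4 |
| theta | 0.833 | 54.5 | 24.4 |
| theta | 1.50 | 45.3 | 21.6 |
| theta | 2.50 | 36.7 | 20.2 |
| zeta | 0.200 | 73.6 | 20.5 |
| zeta | 0.333 | 63.3 | 28.7 |
| zeta | 0.500 | 50.7 | 32.4 |
| zeta | 0.833 | 37.8 | 35.4 |
| zeta | 1.50 | 26.0 | 37.1 |
| zeta | 2.50 | 20.5 | 30.5 |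

(each reading ± 1 percentage point)

- part of the Z that has reacted at the end, alder
- part of the Z that has reacted at the end, ash
- what raising the concentration of L from its lowest to its highest value here does to the part of the Z that has reacted (changes below 5 percentage points count as none) (no change / it falls / it rises)

- the numbers in the tables scatter by 1 percentage point (one standard deviation)
- what has gone from Z into another species counts as reacted, even if it can come back
- a reading or a percentage of Q counts all its forms, free or not

I start from the slope of the curve. Over the first 0.200 min, ln Z falls at 1.00 min⁻¹ in theta and at 1.53 min⁻¹ in zeta. A straight line through these two readings in c(L) leaves a part free of L, 0.363 min⁻¹. It also gives 9.63 mM, the c(L) at which Z is lost as fast by the L-free part as by the part that grows with c(L), my crossover concentration. It carries the scatter of two readings.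

So the L path starts with a share c(L)/(c(L)+crossover) of the loss of Z: 75.7% in alder, 80.2% in ash. In zeta, the nearest run to alder, the slope drops to 0.561 min⁻¹ at the knee, then to 0.238 min⁻¹, below the L-free part. That tail, continued from the last reading, gives 88.7% reacted. I take this as my ceiling for alder, since the curve is still flattening, and I expect ash higher.

The forecast says 85%, 90% and it rises, below my ceiling for alder, holding that “the later stage is slower than simple consumption of L explains”.

The flasks give 83.6% and 92.2%: it rises, by 8.6 percentage points, and the main reason is the difference in c(L).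

    Z ⇌ G (K = 0.660, k = 0.00525 s⁻¹)
    L + E ⇌ J, settled at all times (K = 25000 M⁻¹)
    Z + L → E + Q (k = 0.846 M⁻¹ s⁻¹)
    D ⇌ Q, rate k4*(cs4 - [Q]) while solid is left; crystals form when [Q] > cs4 (solubility = 7.10 mM, k = 0.164 s⁻¹)
    Q ⇌ X (K = 1.72, k = 0.0109 s⁻¹)

Free L in alder ends at 1.90 mM, beneath the crossover. The depletion of L is part of the reason for the stall: with it taken away, alder reaches 99.0% instead of 83.6%. From the constants of the scheme, the forward rate constant of Z to G over that of Z + L gives a crossover of 6.21 mM. The further flask, alder's recipe with 12 mM of L, therefore starts at twice that crossover, with an L share of 65.9%, and ends with 58.6% reacted.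

(All runs were computed on assumed constants, and the scatter is random.)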